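**Retrosynthetic overview**
1. Target 18 ⇒ Δ4-alkene 16: the 5α-OH/4(15)-ene unit comes last from a singlet-oxygen ene reaction; 8β-OAc and 3β-OAng come from face-selective reductions of the C8 and C3 ketones.
2. C7–C11 bond: direct α-(1-methoxycarbonylvinyl)ation of C8 ketone 10 with methyl 2-bromoacrylate (new Pd/zinc-enolate coupling).
3. Ring B (carbonyl β to C10): one-carbon ring expansion of the cyclopentanone of 4 by Wittig methylenation, then a trivalent-iodine-triggered semipinacol 1,2-shift of the quaternary carbon (key step), which delivers C8 as a ketal.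
4. Hydrindenedione 4 ⇐ asymmetric Robinson annulation of 2-methylcyclopentane-1,3-dione with ethyl vinyl ketone (sets C10).
5. Ring order: five-membered ring bought, ring A built first, ring B made last by expansion of the five-membered ring.

Assumption: angelic acid and methyl 2-bromoacrylate are counted as starting materials, smaller atom donors (Wittig salt, MeOH, Ac2O, O2, H2O) as reagents; eudesmane numbering is used (C14 = methyl on C10, C15 on C4, C11–C13 on C7; β = face of the C10 methyl).

**Route**

Step 1
Reactants: 1 2-methylcyclopentane-1,3-dione; 2 ethyl vinyl ketone (pent-1-en-3-one)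
Product: 4 (7aS)-4,7a-dimethyl-2,3,7,7a-tetrahydro-1H-indene-1,5(6H)-dione, via triketone 3 (not isolated)
Conditions: H2O, AcOH (cat.), 75 °C; then crude 3, L-phenylalanine (1 equiv), (1S)-(+)-camphor-10-sulfonic acid (0.5 equiv), DMF, 30 → 70 °C
Reagents that add atoms: none
Why: Michael addition followed by the amino-acid-mediated Hajos–Parrish intramolecular aldol condensation (Robinson annulation), in which the L-phenylalanine enamine differentiates the two enantiotopic ring carbonyls and sets the quaternary carbon (future C10, β-methyl) as S, as established for this 4-methyl Hajos–Parrish-type enedione.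

Step 2
Reactants: 4
Product: 5 (7aR)-4,7a-dimethyl-1-methylidene-1,2,3,6,7,7a-hexahydro-5H-inden-5-one
Conditions: Ph3PCH3Br (2.2 equiv), KOtBu (2.1 equiv), toluene, 0 → 80 °C; aq. NH4Cl
Reagents that add atoms: methyltriphenylphosphonium bromide, C[P+](c1ccccc1)(c1ccccc1)c1ccccc1.[Br-]
Why: Chemoselective Wittig methylenation of the saturated cyclopentanone, the tetrasubstituted enone being less electrophilic and resting as its dienolate (as known for Wieland–Miescher- and Hajos–Parrish-type diones); no stereocentre is touched.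

Step 3
Reactants: 5
Product: 6 (4aR)-6,6-dimethoxy-1,4a-dimethyl-4,4a,5,6,7,8-hexahydronaphthalen-2(3H)-one
Conditions: PhI(OH)OTs (1.1 equiv), dry MeOH, 3 Å MS, −20 → 0 °C; then Et3N
Reagents that add atoms: methanol, CO
Why: Koser-type oxidative ring expansion of an exocyclic alkene by trivalent iodine (the iodine counterpart of the Tl(NO3)3 ring expansion of methylenecycloalkanes): Markovnikov methoxy-iodination places the bulky aryliodonio group on the terminal carbon, and its loss triggers a semipinacol 1,2-shift of the anti-periplanar, more electron-rich quaternary carbon with retention (C10 keeps its configuration), giving six-membered ring B with the oxocarbenium ion trapped by MeOH as the C8 dimethyl ketal.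

Step 4
Reactants: 6
Product: 7 (2S,4aR)-6,6-dimethoxy-1,4a-dimethyl-2,3,4,4a,5,6,7,8-octahydronaphthalen-2-ol
Conditions: NaBH4, CeCl3·7H2O, MeOH, −78 → −40 °C; acetone, then aq. NaHCO3
Reagents that add atoms: none
Why: Luche 1,2-reduction of the enone by axial hydride delivery from the α face (anti to the angular methyl) gives the pseudo-equatorial 3β (3S) allylic alcohol while the ketal masks C8.

Step 5
Reactants: 7; 8 angelic acid
Product: 10 (2S,4aR)-1,4a-dimethyl-6-oxo-2,3,4,4a,5,6,7,8-octahydronaphthalen-2-yl (2Z)-2-methylbut-2-enoate, via angelate ketal 9 (not isolated)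
Conditions: 8, 2,4,6-Cl3C6H2COCl, Et3N, toluene, rt; then 7, 75 °C; then PPTS, acetone/H2O, rt
Reagents that add atoms: water, O
Why: DMAP-free Yamaguchi mixed-anhydride esterification (retention at C3, no angelate-to-tiglate isomerisation) followed by mild acid hydrolysis of the dimethyl ketal, which is much faster than ionisation of the allylic ester.

Step 6
Reactants: 10; 11 methyl 2-bromoacrylate
Product: 14 methyl (3S,7R,10R)-3-angeloyloxy-8-oxoeudesma-4,11(13)-dien-12-oate, via lithium enolate 12 (not isolated), via chlorozinc enolate 13 (not isolated)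
Conditions: LiN(SiMe3)2 (1.0 equiv), THF, −78 °C; ZnCl2 (1.1 equiv), −78 → 0 °C; bis(dibenzylideneacetone)palladium Pd(dba)2 (5 mol %), P(t-Bu)3 (6 mol %), 11 (1.3 equiv, slow addition), 0 °C → rt; pH 7 buffer
Reagents that add atoms: none
Why: Proposed new method: Negishi-type α-alkenylation of a ketone zinc enolate with an α-bromoacrylate — LiN(SiMe3)2 deprotonates kinetically at C7 (away from the neopentyl C9), ZnCl2 gives a soft zinc enolate that resists Michael addition, zerovalent palladium inserts into the C–Br bond of 11, and transmetalation then reductive elimination forge C7–C11, the acidic C7–H letting the product settle as the equatorial 7β (7R) epimer on buffered work-up; the closest known reactions are the Pd-catalysed α-arylation and α-vinylation of ketone, ester and amide (zinc) enolates with aryl and alkenyl bromides, not yet shown for an α-bromoacrylate.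

Step 7
Reactants: 14
Product: 15 methyl (3S,7R,8R,10R)-3-angeloyloxy-8-hydroxyeudesma-4,11(13)-dien-12-oate
Conditions: NaBH4, MeOH/THF, −78 → −40 °C; acetone, then pH 7 buffer
Reagents that add atoms: none
Why: Chemoselective borohydride reduction of the only ketone, with hydride attacking C8 from the α face (equatorial attack) because the axial C10 methyl blocks the β face, gives the axial 8β (8R) alcohol cis to the C7 side chain, as in hydride reductions of 8-oxoeudesmanes.

Step 8
Reactants: 15
Product: 16 methyl (3S,7R,8R,10R)-8-acetoxy-3-angeloyloxyeudesma-4,11(13)-dien-12-oate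
Conditions: crude 15, Ac2O, pyridine, DMAP (cat.), CH2Cl2, 0 °C → rt
Reagents that add atoms: acetic anhydride, CC(=O)OC(C)=O
Why: DMAP-catalysed acetylation of the axial alcohol under non-acidic conditions, run on the crude alcohol so that acylation outruns lactonisation onto the methyl ester; no stereocentre changes.

Step 9
Reactants: 16
Product: 18 methyl (3S,5S,7R,8R,10R)-8-acetoxy-3-angeloyloxy-5-hydroxyeudesma-4(15),11(13)-dien-12-oate, via 5α-hydroperoxide 17 (not isolated)
Conditions: O2, hν (visible), tetraphenylporphyrin (cat.), CH2Cl2, −20 °C; then Me2S, rt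
Reagents that add atoms: dioxygen, O=O
Why: Schenck ene reaction of singlet oxygen with the electron-rich tetrasubstituted C4=C5 alkene from the α face (anti to the angular methyl) abstracts a C15 methyl hydrogen (the hydrogen geminal to the acyloxy group and the equatorial 6α-H are disfavoured) to give the 5α-hydroperoxide with the 4(15)-alkene, which Me2S reduces to the 5α (5S) alcohol; the electron-poor acrylate and angelate alkenes do not react.

**Compound list**
1 | 2-methylcyclopentane-1,3-dione | CC1C(=O)CCC1=O | starting material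
2 | ethyl vinyl ketone (pent-1-en-3-one) | CCC(=O)C=C | starting material
3 | 2-methyl-2-(3-oxopentyl)cyclopentane-1,3-dione | CCC(=O)CCC1(C)C(=O)CCC1=O | intermediate
4 | (7aS)-4,7a-dimethyl-2,3,7,7a-tetrahydro-1H-indene-1,5(6H)-dione | C1CC2=C(C)C(=O)CC[C@]2(C)C1=O | intermediate
5 | (7aR)-4,7a-dimethyl-1-methylidene-1,2,3,6,7,7a-hexahydro-5H-inden-5-one | C1CC2=C(C)C(=O)CC[C@]2(C)C1=C | intermediate
6 | (4aR)-6,6-dimethoxy-1,4a-dimethyl-4,4a,5,6,7,8-hexahydronaphthalen-2(3H)-one | C1CC2=C(C)C(=O)CC[C@]2(C)CC1(OC)OC | intermediate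
7 | (2S,4aR)-6,6-dimethoxy-1,4a-dimethyl-2,3,4,4a,5,6,7,8-octahydronaphthalen-2-ol (3β-OH) | C1CC2=C(C)[C@@H](O)CC[C@]2(C)CC1(OC)OC | intermediate
8 | angelic acid, (2Z)-2-methylbut-2-enoic acid | C/C=C(/C)C(=O)O | starting material
9 | (2S,4aR)-6,6-dimethoxy-1,4a-dimethyl-2,3,4,4a,5,6,7,8-octahydronaphthalen-2-yl (2Z)-2-methylbut-2-enoate | C1CC2=C(C)[C@@H](OC(=O)/C(C)=C\C)CC[C@]2(C)CC1(OC)OC | intermediate
10 | (2S,4aR)-1,4a-dimethyl-6-oxo-2,3,4,4a,5,6,7,8-octahydronaphthalen-2-yl (2Z)-2-methylbut-2-enoate | C1CC2=C(C)[C@@H](OC(=O)/C(C)=C\C)CC[C@]2(C)CC1=O | intermediate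
11 | methyl 2-bromoacrylate | C=C(Br)C(=O)OC | starting material
12 | lithium enolate of 10 (C7=C8) | [Li]OC1=CCC2=C(C)[C@@H](OC(=O)/C(C)=C\C)CC[C@]2(C)C1 | intermediate
13 | chlorozinc enolate of 10 (C7=C8) | Cl[Zn]OC1=CCC2=C(C)[C@@H](OC(=O)/C(C)=C\C)CC[C@]2(C)C1 | intermediate
14 | methyl (3S,7R,10R)-3-angeloyloxy-8-oxoeudesma-4,11(13)-dien-12-oate (7β side chain) | C=C(C(=O)OC)[C@H]1CC2=C(C)[C@@H](OC(=O)/C(C)=C\C)CC[C@]2(C)CC1=O | intermediate
15 | methyl (3S,7R,8R,10R)-3-angeloyloxy-8-hydroxyeudesma-4,11(13)-dien-12-oate (8β-OH) | C=C(C(=O)OC)[C@H]1CC2=C(C)[C@@H](OC(=O)/C(C)=C\C)CC[C@]2(C)C[C@H]1O | intermediate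
16 | methyl (3S,7R,8R,10R)-8-acetoxy-3-angeloyloxyeudesma-4,11(13)-dien-12-oate | C=C(C(=O)OC)[C@H]1CC2=C(C)[C@@H](OC(=O)/C(C)=C\C)CC[C@]2(C)C[C@H]1OC(C)=O | intermediate
17 | methyl (3S,5S,7R,8R,10R)-8-acetoxy-3-angeloyloxy-5-hydroperoxyeudesma-4(15),11(13)-dien-12-oate | C=C(C(=O)OC)[C@H]1C[C@@]2(OO)C(=C)[C@@H](OC(=O)/C(C)=C\C)CC[C@]2(C)C[C@H]1OC(C)=O | intermediate
18 | methyl (3S,5S,7R,8R,10R)-8-acetoxy-3-angeloyloxy-5-hydroxyeudesma-4(15),11(13)-dien-12-oate (3β-OAng, 5α-OH, 7β side chain, 8β-OAc, 10β-Me) | C=C(C(=O)OC)[C@H]1C[C@@]2(O)C(=C)[C@@H](OC(=O)/C(C)=C\C)CC[C@]2(C)C[C@H]1OC(C)=O | target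

**Totals and risks**

Total step count: 9. Longest linear sequence: 9 (fully linear; 1, 2, 8 and 11 are bought).

Risk A (step 6, the new coupling). Possible failures are Michael addition of the enolate to 11, β-hydride elimination from the palladium enolate, ionisation of the allylic angelate by zerovalent palladium, and base-induced isomerisation of 14 to the conjugated alkylidene. Known-chemistry fallback, setting out from 10 and returning at 14: condensation of 10 with pyrrolidine (benzene, 4 Å MS) gives the less substituted pyrrolidine enamine F6 (double bond towards C7). This adds at −78 °C to methyl (E)-3-nitroacrylate F5 at the ester-bearing carbon (the McMurry–Patterson α-acrylate cation equivalent). F5 is made beforehand from methyl acrylate with I2/N2O4 via methyl 2-iodo-3-nitropropanoate F4, followed by NaOAc. Aqueous work-up gives the nitro keto ester F7, and Et3N at 0 °C eliminates HNO2 to give 14.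

Risk B (step 3, ring expansion). In an all-alkyl system the preference for migration of the quaternary carbon over the CH2 carbon is predicted but not guaranteed, and vicinal dimethoxylation or partial ketal loss may compete. Fallback, setting out from 5 and returning at 6: mCPBA epoxidises only the exocyclic alkene (α face) to the spiro-epoxide F1. PhSeNa opens it at the CH2 terminus to the β-hydroxy selenide F2. Krief semipinacol ring expansion (AgBF4 on Al2O3, CH2Cl2), documented to proceed with migration of the more substituted carbon, gives the enedione F3. Selective ketalisation of the saturated ketone (HC(OMe)3, MeOH, PPTS, 0 °C) returns to 6.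

Risk C (step 9, photooxygenation). Hydrogen abstraction at C3 or C6, or β-face attack, would give isomeric hydroperoxides. Fallback, setting out from 16 and returning at 18: mCPBA (NaHCO3, CH2Cl2, 0 °C) attacks the tetrasubstituted alkene anti to the angular methyl and the 3β-acyloxy group to give the 4α,5α-epoxide F8. Yamamoto isomerisation with diethylaluminium 2,2,6,6-tetramethylpiperidide, Et2Al(TMP), in toluene at −20 → 0 °C removes a C15 hydrogen syn to the epoxide oxygen and opens it to 18.

**Further compounds**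
F1 | step 3 | (1R,7aS)-4,7a-dimethyl-2,3,7,7a-tetrahydrospiro[indene-1,2′-oxiran]-5(6H)-one (epoxide oxygen α) | C1CC2=C(C)C(=O)CC[C@]2(C)[C@@]13CO3
F2 | step 3 | (1R,7aS)-1-hydroxy-4,7a-dimethyl-1-[(phenylselanyl)methyl]-1,2,3,6,7,7a-hexahydro-5H-inden-5-one | C1CC2=C(C)C(=O)CC[C@]2(C)[C@@]1(O)C[Se]c3ccccc3
F3 | step 3 | (4aR)-1,4a-dimethyl-4,4a,7,8-tetrahydronaphthalene-2,6(3H,5H)-dione | C1CC2=C(C)C(=O)CC[C@]2(C)CC1=O
F4 | step 6 | methyl 2-iodo-3-nitropropanoate (racemic) | COC(=O)C(I)C[N+](=O)[O-]
F5 | step 6 | methyl (E)-3-nitroacrylate | COC(=O)/C=C/[N+](=O)[O-]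
F6 | step 6 | (2S,4aR)-1,4a-dimethyl-6-(pyrrolidin-1-yl)-2,3,4,4a,5,8-hexahydronaphthalen-2-yl (2Z)-2-methylbut-2-enoate | N1(CCCC1)C2=CCC3=C(C)[C@@H](OC(=O)/C(C)=C\C)CC[C@]3(C)C2
F7 | step 6 | methyl (3S,7R,10R)-3-angeloyloxy-13-nitro-8-oxoeudesm-4-en-12-oate (both C11 epimers) | COC(=O)C(C[N+](=O)[O-])[C@H]1CC2=C(C)[C@@H](OC(=O)/C(C)=C\C)CC[C@]2(C)CC1=O
F8 | step 9 | methyl (3S,4R,5S,7R,8R,10R)-8-acetoxy-3-angeloyloxy-4,5-epoxyeudesm-11(13)-en-12-oate (4α,5α-epoxide) | C=C(C(=O)OC)[C@H]1C[C@@]23O[C@]2(C)[C@@H](OC(=O)/C(C)=C\C)CC[C@]3(C)C[C@H]1OC(C)=O
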